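## The problem

Compound 34 is a cembranolide: a 14-membered carbocycle (C1–C14) with three (E)-trisubstituted olefins (C3=C4, C7=C8, C11=C12), trans-fused at C1/C2 to an α-methylene-γ-butyrolactone (C1–C15(=C17H2)–C16(=O)–O–C2), and carrying an allylic acetate at C6. Three stereocentres must be set. C1 (R) and C2 (S) are neighbours on the lactone, so one can direct the other. C6 (R) is separated from them by the C3=C4 olefin and the C5 methylene, so it needs reagent control, as does the first centre of the C1/C2 pair. The ring has no polar handle between C9 and C14, so closure has to be a C–C bond formation that leaves all three olefin geometries untouched. The exocyclic enoate is a strong Michael acceptor that will not survive boranes, organometallics or nucleophilic base. The C6 acetate and the C2 lactone oxygen are both allylic leaving groups, which argues for late unveiling and mild closing steps. The enabling feature is the substitution pattern of the lactone: C2, C1 and C15 carry in sequence the C3 alkenyl chain, the C14 chain and the C17 methylene. That is the pattern left when a carbon nucleophile and then a carbon electrophile add across the C1=C15 bond of a γ-alkenyl butenolide whose only stereocentre is C2.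

## Retrosynthesis

**Unmasking (34 ⇒ 32 ⇒ 31 ⇒ 30).** No skeletal bond is cut. The C15=C17 olefin is traced to the dimethylaminomethyl group of 32 (quaternization to 33, then elimination), the acetate to alcohol 31, and that to silyl ether 30. The exocyclic enoate would undergo conjugate hydroboration and base addition, and an allylic acetate would be ionized by palladium, so both are introduced only after the ring is closed. The forward steps are a desilylation, an acetylation and a mild E1cB elimination.

**Ring closure (30 ⇒ 28).** The C12–C13 bond is cut. Closure at an olefin by metathesis could not secure a trisubstituted (E)-alkene in a macrocycle, and closure at C5–C6 or C2–C3 would create a stereocentre during macrocyclization. The C12–C13 bond is an sp2–sp3 bond with no stereochemical content. Precursor 28 is acyclic apart from the lactone and already holds every stereocentre and olefin geometry. The forward reaction requires hydroboration of the only monosubstituted alkene (via borane 29) and a B-alkyl Suzuki–Miyaura coupling with retention at the alkenyl iodide under high dilution.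

**Three-component union on the lactone (28 ⇒ 24 + 25 + 26).** The C1–C14 and C15–C17 bonds are cut. This removes the C14 chain and the masked methylene in one operation and leaves butenolide 24 with C2 as its only lactone stereocentre. The alternative of alkylating a preformed saturated lactone twice would need two enolate steps and a separate way to set C1. The forward reaction requires anti 1,4-addition of vinylmagnesium bromide 25 and capture of silyl ketene acetal 27 by iminium salt 26.

**Butenolide (24 ⇒ 22 ⇒ 19 + 20).** The lactone C16–O bond and the C1–C2 bond are cut. A (Z)-γ-hydroxy enoate 23 lactonizes on formation, and it comes from ynoate 22 by semihydrogenation. Compound 22 is the adduct of methyl propiolate 20 with enal 19, so C2 is set by a catalytic asymmetric alkynylation in an open chain. This is preferred to an olefination approach, which would need an epimerizable α-oxygenated aldehyde. The alkynylation must be catalyst-controlled, because the C6 centre is too remote to help.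

**C5–C6 bond (19 ⇒ 18 ⇒ 17 ⇒ 16 ⇒ 11 + 14).** Enal 19 is reached from ester 17 through alcohol 18, and 17 is the silyl ether of aldol 16. Cutting C5–C6 of 16 gives enal 11 and silyl dienol ether 14, made from methyl 3-methylbut-2-enoate 12. A vinylogous Mukaiyama aldol delivers C2–C5 with the (E)-C3=C4 olefin and the C6 carbinol in one step. A stepwise acetate aldol followed by olefination of a methyl ketone would be longer and poorly (E)-selective. The forward reaction must be γ-selective and enantioselective.

**Iodide fragment (11 ⇒ 10 ⇒ 8 ⇒ 7 ⇒ 2 + 3; 2 ⇐ 1).** The C12–I bond is traced to a methyl-substituted alkyne (8 to 10 by hydrozirconation–iodination), which is the reliable route to an (E)-2-iodoalk-2-ene. The C8–C9 bond of enoate 7 is cut to the copper reagent from bromide 2 and methyl but-2-ynoate 3, since syn-carbocupration fixes the (E)-C7=C8 geometry. Bromide 2 comes from pent-3-yn-1-ol 1.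

## Roads not taken

**Alternative 1:** The cut is at C6–C7 and at the C8–methyl bond. The ynal A2 (lactone in place, aldehyde at C6, terminal alkyne C7≡C8) would be cyclized with Ni(cod)2 and ZnMe2. Zerovalent nickel couples aldehyde and alkyne oxidatively to an oxanickelacycle, zinc transfers methyl to nickel, and reductive elimination gives the trienol A1 with (E)-C7=C8 by syn addition.

- Merits: one step closes the ring, installs the C8 methyl, fixes the C7=C8 geometry and frees the C6 hydroxyl for acetylation. No alkenyl iodide or borane is needed.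
- Weak points: C6 would be created during macrocyclization under the influence of a lactone dyad many atoms away, which gives no basis for prediction. A2 contains a β,γ-unsaturated aldehyde (C3=C4–C5–C6HO) that tends to move into conjugation. Direct methyl transfer to the aldehyde competes at high dilution. The C17 methylene still has to be added afterwards by enolate chemistry.
- Comparison: this closure is more step-economic than the chosen hydroboration–coupling and could save about three steps if the C6 selectivity were favourable. The chosen plan sets against this that C6 and C2 are each fixed by catalyst control in an open chain, and that its ring closure creates neither a stereocentre nor an olefin geometry. A2 would in any case need the same butenolide chemistry to build its C1/C2 dyad.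

**Alternative 2:** The cut is at C1–C15 and O–C2. The macrocyclic (1E,3E)-diene A4 would be annulated with 2-bromoacrylic acid A5 using Pd(OAc)2, a chiral phosphine and K2CO3. Oxidative addition of the C–Br bond, carbopalladation at C1 and capture of the C2–C4 π-allyl by the carboxylate at C2 would give the α-methylene lactone A3.

- Merits: this is the most convergent plan. The lactone and its methylene arrive together and unmasked, so no Mannich detour is needed, and A4 has a single stereocentre. After ring formation it is shorter than the chosen plan (two steps to 34 instead of four).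
- Weak points: the diene is internal at both ends (C1 disubstituted, C4 trisubstituted), the least documented substrate class for this annulation. Insertion must occur at C1 and not C4, and the carboxylate must attack C2 and not C4. The absolute configuration of C1/C2 would have to be imposed by the ligand on a flexible macrocycle against the bias of C6. The C3=C4 geometry is regenerated from a π-allyl and is no longer secured. A4 still needs its own macrocyclization.
- Comparison: the chosen plan is longer at the end. It sets against that a C2 centre from an open-chain catalytic addition, a C1 centre from anti addition on a rigid five-membered ring, and a C3=C4 geometry fixed from the aldol stage onward.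

**Alternative 3:** The cut is at C13–C14. The 16-membered macrolactone A7 has C14 as the α-carbon of a phenylsulfonylacetate esterified to the C13 allylic alcohol. Pd(PPh3)4 would ionize it to a C11–C13 π-allyl carboxylate, decarboxylation would give the C14 sulfonyl carbanion, and recombination at C13 would contract the ring to A6. Reductive desulfonylation would follow.

- Merits: the ring is first assembled by macrolactonization, the most reliable closure at this size. The C–C bond then forms within an ion pair, so no high dilution is needed for that step, and no organoborane or aqueous base is involved. In reliability of ring formation this road is arguably better than the chosen one.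
- Weak points: the C2 lactone oxygen of A7 is a second allylic ester that zerovalent palladium can ionize at the temperature a sulfonylacetate needs for decarboxylation, which risks C2. The C11–C13 allyl unit can be attacked at C11 and can isomerize to the (Z)-olefin. One bond costs three operations (macrolactonization, contraction, desulfonylation) plus the C13 oxidation level, and the reducing metals used for desulfonylation limit what may be present.
- Comparison: the chosen plan goes from 28 to 30 in one operation, transfers the C11=C12 geometry with retention from an alkenyl iodide, and engages palladium at the iodide at moderate temperature.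

Key step: step 13

Remark: locants C1–C17 in the prose follow the cembrane numbering of the first section; systematic names carry their own locants.
Assumption: in steps 7 and 11 the catalyst antipode is the one that delivers the nucleophile to the Re face of the aldehyde (this gives 5R in 16 and 4S in 22); if the first experiment shows the opposite sense, the other antipode is used.

## Route

Step 1
Reactants: 1 pent-3-yn-1-ol
Product: 2 5-bromopent-2-yne
Conditions: CBr4, PPh3, CH2Cl2, 0 °C → rt
Reagents that add atoms: carbon tetrabromide, BrC(Br)(Br)Br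
Why: Appel bromination of a primary alcohol; the internal alkyne is inert to the phosphonium intermediate.

Step 2
Reactants: 2 5-bromopent-2-yne; 3 methyl but-2-ynoate
Product: 7 methyl (2E)-3-methyloct-2-en-6-ynoate, via pent-3-yn-1-ylmagnesium bromide 4 (not isolated), via pent-3-yn-1-ylcopper 5 (not isolated), via alkenylcopper adduct 6 (not isolated)
Conditions: Mg, THF, rt; CuBr·SMe2 (1 equiv), −40 °C; 3, −78 °C; aq. NH4Cl, −78 °C → rt
Reagents that add atoms: none
Why: Syn-carbocupration of a 2-ynoate by a Grignard-derived organocopper reagent and protonation of the alkenylcopper with retention place the new chain trans to the ester, giving the (E)-enoate; keeping −78 °C prevents geometric equilibration through the allenoate.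

Step 3
Reactants: 7 methyl (2E)-3-methyloct-2-en-6-ynoate
Product: 8 (2E)-3-methyloct-2-en-6-yn-1-ol
Conditions: iBu2AlH (2.2 equiv), CH2Cl2, −78 °C; aq. potassium sodium tartrate
Reagents that add atoms: none
Why: 1,2-Reduction of an enoate to the allylic alcohol by iBu2AlH at low temperature; alkyne and olefin geometry are untouched.

Step 4
Reactants: 8 (2E)-3-methyloct-2-en-6-yn-1-ol
Product: 10 (2E,6E)-7-iodo-3-methylocta-2,6-dien-1-ol, via alkenylzirconocene chloride 9 (not isolated)
Conditions: Cp2Zr(H)Cl (3 equiv), THF, rt → 50 °C; I2, THF, 0 °C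
Reagents that add atoms: iodine, II
Why: Hydrozirconation of a methyl-substituted alkyne is a syn addition, and with excess reagent (one equivalent is consumed by the hydroxyl) it equilibrates to place zirconium on the carbon next to the methyl group; iodinolysis with retention gives the (E)-2-iodoalk-2-ene, and the trisubstituted olefin is not hydrozirconated.

Step 5
Reactants: 10 (2E,6E)-7-iodo-3-methylocta-2,6-dien-1-ol
Product: 11 (2E,6E)-7-iodo-3-methylocta-2,6-dienal
Conditions: MnO2, CH2Cl2, rt
Reagents that add atoms: none
Why: Neutral MnO2 oxidation of an allylic alcohol keeps the (2E) geometry and the alkenyl iodide.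

Step 6
Reactants: 12 methyl 3-methylbut-2-enoate
Product: 14 tert-butyl[(1-methoxy-3-methylbuta-1,3-dien-1-yl)oxy]dimethylsilane, via lithium dienolate 13 (not isolated)
Conditions: LiN(iPr)2, THF, −78 °C; TBSCl, DMPU, −78 °C → rt
Reagents that add atoms: tert-butyldimethylsilyl chloride, CC(C)(C)[Si](C)(C)Cl
Why: γ-Deprotonation of the β,β-dimethyl enoate and O-silylation give the silyl dienol ether; the ketene acetal geometry is not controlled and does not matter, because the reagent reacts at its remote γ-carbon.

Step 7
Reactants: 11 (2E,6E)-7-iodo-3-methylocta-2,6-dienal; 14 tert-butyl[(1-methoxy-3-methylbuta-1,3-dien-1-yl)oxy]dimethylsilane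
Product: 16 methyl (2E,5R,6E,10E)-5-hydroxy-11-iodo-3,7-dimethyldodeca-2,6,10-trienoate, via trichlorosilyl aldolate 15 (not isolated)
Conditions: SiCl4 (1.1 equiv), chiral 1,1'-binaphthyl-2,2'-diamine-derived bisphosphoramide (5 mol %), iPr2NEt (10 mol %), CH2Cl2, −78 °C; aq. NaHCO3
Reagents that add atoms: none
Why: Vinylogous Mukaiyama aldol under Lewis-base-activated SiCl4 catalysis: the phosphoramide-bound trichlorosilyl cation activates the enal and the dienol ether attacks through its unhindered γ-carbon in an open transition state, which gives the (E)-enoate; the catalyst antipode directing Re-face attack sets the carbinol as (5R), which becomes C6 of the target.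

Step 8
Reactants: 16 methyl (2E,5R,6E,10E)-5-hydroxy-11-iodo-3,7-dimethyldodeca-2,6,10-trienoate
Product: 17 methyl (2E,5R,6E,10E)-5-{[tert-butyl(dimethyl)silyl]oxy}-11-iodo-3,7-dimethyldodeca-2,6,10-trienoate
Conditions: TBSCl, imidazole, DMF, rt
Reagents that add atoms: tert-butyldimethylsilyl chloride, CC(C)(C)[Si](C)(C)Cl
Why: Silylation of a secondary allylic alcohol; the silyl ether is not an allylic leaving group toward copper or palladium and survives hydride, zinc, borane and base in the following steps.

Step 9
Reactants: 17 methyl (2E,5R,6E,10E)-5-{[tert-butyl(dimethyl)silyl]oxy}-11-iodo-3,7-dimethyldodeca-2,6,10-trienoate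
Product: 18 (2E,5R,6E,10E)-5-{[tert-butyl(dimethyl)silyl]oxy}-11-iodo-3,7-dimethyldodeca-2,6,10-trien-1-ol
Conditions: iBu2AlH (2.2 equiv), CH2Cl2, −78 °C; aq. potassium sodium tartrate
Reagents that add atoms: none
Why: 1,2-Reduction of the enoate; silyl ether, alkenyl iodide and olefin geometries are unaffected at −78 °C.

Step 10
Reactants: 18 (2E,5R,6E,10E)-5-{[tert-butyl(dimethyl)silyl]oxy}-11-iodo-3,7-dimethyldodeca-2,6,10-trien-1-ol
Product: 19 (2E,5R,6E,10E)-5-{[tert-butyl(dimethyl)silyl]oxy}-11-iodo-3,7-dimethyldodeca-2,6,10-trienal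
Conditions: MnO2, CH2Cl2, rt
Reagents that add atoms: none
Why: Selective allylic oxidation under neutral conditions, which avoids (2E)/(2Z) isomerization and base-induced elimination of the δ-silyloxy group.

Step 11
Reactants: 19 (2E,5R,6E,10E)-5-{[tert-butyl(dimethyl)silyl]oxy}-11-iodo-3,7-dimethyldodeca-2,6,10-trienal; 20 methyl prop-2-ynoate
Product: 22 methyl (4S,5E,8R,9E,13E)-8-{[tert-butyl(dimethyl)silyl]oxy}-4-hydroxy-14-iodo-6,10-dimethylpentadeca-5,9,13-trien-2-ynoate, via methylzinc alkynide 21 (not isolated)
Conditions: ProPhenol ligand (20 mol %), Me2Zn (3 equiv), toluene, 4 °C; aq. NH4Cl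
Reagents that add atoms: none
Why: Catalytic asymmetric alkynylation of an enal: the dinuclear zinc–ProPhenol complex binds the aldehyde and the zinc alkynide formed from 20 and Me2Zn and delivers the alkynyl group to the Re face, setting (4S), which becomes C2 of the target; the remote silyloxy centre should not override catalyst control.

Step 12
Reactants: 22 methyl (4S,5E,8R,9E,13E)-8-{[tert-butyl(dimethyl)silyl]oxy}-4-hydroxy-14-iodo-6,10-dimethylpentadeca-5,9,13-trien-2-ynoate
Product: 24 (5R)-5-[(1E,4R,5E,9E)-4-{[tert-butyl(dimethyl)silyl]oxy}-10-iodo-2,6-dimethylundeca-1,5,9-trien-1-yl]furan-2(5H)-one, via (Z)-hydroxy enoate 23 (not isolated)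
Conditions: H2 (1 atm), Pd/CaCO3 poisoned with Pb(OAc)2, quinoline, EtOAc, rt; then PPTS (cat.), CH2Cl2, rt
Reagents that add atoms: none
Why: Syn semihydrogenation of the electron-poor alkyne on lead-poisoned palladium gives the (Z)-γ-hydroxy enoate, which lactonizes to the butenolide; quinoline and stopping after one equivalent of hydrogen are meant to spare the trisubstituted olefins and the alkenyl iodide, and the carbinol centre is not touched (its descriptor changes to R only through priorities).

Step 13
Reactants: 24 (5R)-5-[(1E,4R,5E,9E)-4-{[tert-butyl(dimethyl)silyl]oxy}-10-iodo-2,6-dimethylundeca-1,5,9-trien-1-yl]furan-2(5H)-one; 25 ethenylmagnesium bromide; 26 N,N-dimethylmethaniminium iodide (Eschenmoser's salt)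
Product: 28 (3S,4R,5R)-5-[(1E,4R,5E,9E)-4-{[tert-butyl(dimethyl)silyl]oxy}-10-iodo-2,6-dimethylundeca-1,5,9-trien-1-yl]-3-[(dimethylamino)methyl]-4-ethenyloxolan-2-one, via silyl ketene acetal 27 (not isolated)
Conditions: CuBr·SMe2 (10 mol %), Me3SiCl (3 equiv), THF, −78 °C; then 26, CH2Cl2, −78 °C → rt; aq. NaHCO3
Reagents that add atoms: none
Why: Transmetalation of 25 to copper gives a vinylcopper species that forms a π-complex with the C1=C15 bond of 24 and adds to C1; Me3SiCl silylates the enolate oxygen, speeds reductive elimination from the trivalent copper intermediate and releases silyl ketene acetal 27 while returning monovalent copper to the cycle. The iminium ion of 26 then alkylates C15 of 27 (Mannich reaction of a silyl ketene acetal) and iodide removes the silyl group, giving β-amino lactone 28. The closest known reaction type is the copper-catalysed, chlorosilane-accelerated conjugate addition of Grignard reagents to γ-substituted butenolides with capture of the enolate by an iminium salt. No ring is closed: two acyclic bonds (C1–C14 and C15–C17) form on the existing five-membered ring. The new C1 centre is controlled by C2, because the nucleophile approaches the planar butenolide on the face opposite the C2 alkenyl chain, which gives the 1,2-trans lactone. The C15 centre is controlled by C1 (alkylation anti to the vinyl group), is temporary and disappears in step 17. The step needs 1,4-addition in preference to allylic displacement of the lactone oxygen at C4, to γ-deprotonation at C2 and to any reaction of the alkenyl iodide; the fully substituted C4 terminus, the low basicity of the vinyl reagent, the fast silyl-accelerated addition at −78 °C and the inertness of an alkenyl iodide toward a vinyl Grignard reagent at that temperature should secure this.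

Step 14
Reactants: 28 (3S,4R,5R)-5-[(1E,4R,5E,9E)-4-{[tert-butyl(dimethyl)silyl]oxy}-10-iodo-2,6-dimethylundeca-1,5,9-trien-1-yl]-3-[(dimethylamino)methyl]-4-ethenyloxolan-2-one
Product: 30 (3S,3aR,6E,10E,12R,14E,15aR)-12-{[tert-butyl(dimethyl)silyl]oxy}-3-[(dimethylamino)methyl]-6,10,14-trimethyl-3a,4,5,8,9,12,13,15a-octahydrocyclotetradeca[b]furan-2(3H)-one, via B-alkyl-9-BBN borane 29 (not isolated)
Conditions: 9-BBN (3 equiv), THF, 0 °C → rt; then slow addition to PdCl2(dppf) (20 mol %), AsPh3, Cs2CO3, DMF/THF/H2O, 50 °C, 1 mM
Reagents that add atoms: none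
Why: 9-BBN hydroborates the only monosubstituted alkene at its terminal carbon C13 and leaves the trisubstituted olefins and the alkenyl iodide alone; B-alkyl Suzuki–Miyaura coupling (oxidative addition at C12–I, transmetalation of the hydroxyborate, reductive elimination) then forms C12–C13 with retention of the (E)-geometry and closes the 14-membered ring under high dilution. No stereocentre is formed; the Mannich base keeps C15 saturated so that neither borane nor aqueous base meets a Michael acceptor.

Step 15
Reactants: 30 (3S,3aR,6E,10E,12R,14E,15aR)-12-{[tert-butyl(dimethyl)silyl]oxy}-3-[(dimethylamino)methyl]-6,10,14-trimethyl-3a,4,5,8,9,12,13,15a-octahydrocyclotetradeca[b]furan-2(3H)-one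
Product: 31 (3S,3aR,6E,10E,12R,14E,15aR)-3-[(dimethylamino)methyl]-12-hydroxy-6,10,14-trimethyl-3a,4,5,8,9,12,13,15a-octahydrocyclotetradeca[b]furan-2(3H)-one
Conditions: HF·pyridine, pyridine/THF, 0 °C → rt
Reagents that add atoms: none
Why: Buffered fluoride cleavage of the secondary silyl ether; the conditions are not basic enough to open the lactone or eliminate the amine and not acidic enough to ionize the allylic carbinol.

Step 16
Reactants: 31 (3S,3aR,6E,10E,12R,14E,15aR)-3-[(dimethylamino)methyl]-12-hydroxy-6,10,14-trimethyl-3a,4,5,8,9,12,13,15a-octahydrocyclotetradeca[b]furan-2(3H)-one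
Product: 32 (3S,3aR,6E,10E,12R,14E,15aR)-3-[(dimethylamino)methyl]-6,10,14-trimethyl-2-oxo-2,3,3a,4,5,8,9,12,13,15a-decahydrocyclotetradeca[b]furan-12-yl acetate
Conditions: Ac2O, pyridine, DMAP (cat.), CH2Cl2, rt
Reagents that add atoms: acetic anhydride, CC(=O)OC(C)=O
Why: Acylation of the secondary allylic alcohol with retention at C6; the tertiary amine is not acylated, and the acetate is introduced only after the last palladium step.

Step 17
Reactants: 32 (3S,3aR,6E,10E,12R,14E,15aR)-3-[(dimethylamino)methyl]-6,10,14-trimethyl-2-oxo-2,3,3a,4,5,8,9,12,13,15a-decahydrocyclotetradeca[b]furan-12-yl acetate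
Product: 34 (3aR,6E,10E,12R,14E,15aS)-6,10,14-trimethyl-3-methylidene-2-oxo-2,3,3a,4,5,8,9,12,13,15a-decahydrocyclotetradeca[b]furan-12-yl acetate (CNP0206931.1), via trimethylammonium iodide 33 (not isolated)
Conditions: MeI, THF, rt; then aq. NaHCO3, CH2Cl2, rt
Reagents that add atoms: none
Why: N-Methylation gives the quaternary ammonium salt, whose C15–H is α to the lactone carbonyl, so mild base effects E1cB loss of trimethylamine to the exocyclic methylene (quaternization–elimination of a Mannich base); C15 is destroyed, C1, C2 and C6 are untouched (the C2 descriptor becomes S only through priorities), and hydrogencarbonate spares the acetate.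

## Compound list

1 | pent-3-yn-1-ol | CC#CCCO | starting material
2 | 5-bromopent-2-yne | CC#CCCBr | intermediate
3 | methyl but-2-ynoate | CC#CC(=O)OC | starting material
4 | pent-3-yn-1-ylmagnesium bromide | CC#CCC[Mg]Br | intermediate
5 | pent-3-yn-1-ylcopper | CC#CCC[Cu] | intermediate
6 | methyl (2Z)-2-cuprio-3-methyloct-2-en-6-ynoate (alkenylcopper adduct) | COC(=O)/C([Cu])=C(\C)CCC#CC | intermediate
7 | methyl (2E)-3-methyloct-2-en-6-ynoate | COC(=O)/C=C(\C)CCC#CC | intermediate
8 | (2E)-3-methyloct-2-en-6-yn-1-ol | CC#CCC/C(C)=C/CO | intermediate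
9 | chlorobis(cyclopentadienyl)[(2E,6E)-8-{[chlorobis(cyclopentadienyl)zirconio]oxy}-6-methylocta-2,6-dien-2-yl]zirconium (alkenylzirconocene chloride, hydroxyl as zirconium alkoxide; cyclopentadienyl drawn σ-bonded) | C/C(=C\CC/C(C)=C/CO[Zr](Cl)(C1C=CC=C1)C1C=CC=C1)[Zr](Cl)(C1C=CC=C1)C1C=CC=C1 | intermediate
10 | (2E,6E)-7-iodo-3-methylocta-2,6-dien-1-ol | C/C(I)=C\CC/C(C)=C/CO | intermediate
11 | (2E,6E)-7-iodo-3-methylocta-2,6-dienal | C/C(I)=C\CC/C(C)=C/C=O | intermediate
12 | methyl 3-methylbut-2-enoate | CC(C)=CC(=O)OC | starting material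
13 | lithium 1-methoxy-3-methylbuta-1,3-dien-1-olate | [Li+].[O-]C(OC)=CC(C)=C | intermediate
14 | tert-butyl[(1-methoxy-3-methylbuta-1,3-dien-1-yl)oxy]dimethylsilane (ketene acetal geometry not defined) | C=C(C)C=C(OC)O[Si](C)(C)C(C)(C)C | intermediate
15 | methyl (2E,5R,6E,10E)-11-iodo-3,7-dimethyl-5-[(trichlorosilyl)oxy]dodeca-2,6,10-trienoate | COC(=O)/C=C(\C)C[C@@H](O[Si](Cl)(Cl)Cl)/C=C(\C)CC/C=C(\C)I | intermediate
16 | methyl (2E,5R,6E,10E)-5-hydroxy-11-iodo-3,7-dimethyldodeca-2,6,10-trienoate | COC(=O)/C=C(\C)C[C@@H](O)/C=C(\C)CC/C=C(\C)I | intermediate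
17 | methyl (2E,5R,6E,10E)-5-{[tert-butyl(dimethyl)silyl]oxy}-11-iodo-3,7-dimethyldodeca-2,6,10-trienoate | COC(=O)/C=C(\C)C[C@@H](O[Si](C)(C)C(C)(C)C)/C=C(\C)CC/C=C(\C)I | intermediate
18 | (2E,5R,6E,10E)-5-{[tert-butyl(dimethyl)silyl]oxy}-11-iodo-3,7-dimethyldodeca-2,6,10-trien-1-ol | OC/C=C(\C)C[C@@H](O[Si](C)(C)C(C)(C)C)/C=C(\C)CC/C=C(\C)I | intermediate
19 | (2E,5R,6E,10E)-5-{[tert-butyl(dimethyl)silyl]oxy}-11-iodo-3,7-dimethyldodeca-2,6,10-trienal | O=C/C=C(\C)C[C@@H](O[Si](C)(C)C(C)(C)C)/C=C(\C)CC/C=C(\C)I | intermediate
20 | methyl prop-2-ynoate (methyl propiolate) | C#CC(=O)OC | starting material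
21 | methyl 3-(methylzincio)prop-2-ynoate | COC(=O)C#C[Zn]C | intermediate
22 | methyl (4S,5E,8R,9E,13E)-8-{[tert-butyl(dimethyl)silyl]oxy}-4-hydroxy-14-iodo-6,10-dimethylpentadeca-5,9,13-trien-2-ynoate | COC(=O)C#C[C@@H](O)/C=C(\C)C[C@@H](O[Si](C)(C)C(C)(C)C)/C=C(\C)CC/C=C(\C)I | intermediate
23 | methyl (2Z,4R,5E,8R,9E,13E)-8-{[tert-butyl(dimethyl)silyl]oxy}-4-hydroxy-14-iodo-6,10-dimethylpentadeca-2,5,9,13-tetraenoate | COC(=O)/C=C\[C@@H](O)/C=C(\C)C[C@@H](O[Si](C)(C)C(C)(C)C)/C=C(\C)CC/C=C(\C)I | intermediate
24 | (5R)-5-[(1E,4R,5E,9E)-4-{[tert-butyl(dimethyl)silyl]oxy}-10-iodo-2,6-dimethylundeca-1,5,9-trien-1-yl]furan-2(5H)-one | O=C1C=C[C@H](/C=C(\C)C[C@@H](O[Si](C)(C)C(C)(C)C)/C=C(\C)CC/C=C(\C)I)O1 | intermediate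
25 | ethenylmagnesium bromide (vinylmagnesium bromide) | C=C[Mg]Br | starting material
26 | N,N-dimethylmethaniminium iodide (Eschenmoser's salt) | C=[N+](C)C.[I-] | starting material
27 | {[(4R,5R)-5-[(1E,4R,5E,9E)-4-{[tert-butyl(dimethyl)silyl]oxy}-10-iodo-2,6-dimethylundeca-1,5,9-trien-1-yl]-4-ethenyl-4,5-dihydrofuran-2-yl]oxy}trimethylsilane | C[Si](C)(C)OC1=C[C@@H](C=C)[C@H](/C=C(\C)C[C@@H](O[Si](C)(C)C(C)(C)C)/C=C(\C)CC/C=C(\C)I)O1 | intermediate
28 | (3S,4R,5R)-5-[(1E,4R,5E,9E)-4-{[tert-butyl(dimethyl)silyl]oxy}-10-iodo-2,6-dimethylundeca-1,5,9-trien-1-yl]-3-[(dimethylamino)methyl]-4-ethenyloxolan-2-one (trans,trans lactone) | CN(C)C[C@H]1C(=O)O[C@@H](/C=C(\C)C[C@@H](O[Si](C)(C)C(C)(C)C)/C=C(\C)CC/C=C(\C)I)[C@@H]1C=C | intermediate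
29 | (3S,4R,5R)-4-[2-(9-borabicyclo[3.3.1]nonan-9-yl)ethyl]-5-[(1E,4R,5E,9E)-4-{[tert-butyl(dimethyl)silyl]oxy}-10-iodo-2,6-dimethylundeca-1,5,9-trien-1-yl]-3-[(dimethylamino)methyl]oxolan-2-one | CN(C)C[C@H]1C(=O)O[C@@H](/C=C(\C)C[C@@H](O[Si](C)(C)C(C)(C)C)/C=C(\C)CC/C=C(\C)I)[C@@H]1CCB1C2CCCC1CCC2 | intermediate
30 | (3S,3aR,6E,10E,12R,14E,15aR)-12-{[tert-butyl(dimethyl)silyl]oxy}-3-[(dimethylamino)methyl]-6,10,14-trimethyl-3a,4,5,8,9,12,13,15a-octahydrocyclotetradeca[b]furan-2(3H)-one (cembrane locants: 1R,2R,6R,15S; spatial arrangement at C1, C2, C6 as in 34) | CN(C)C[C@H]1C(=O)O[C@H]2/C=C(\C)C[C@@H](O[Si](C)(C)C(C)(C)C)/C=C(\C)CC/C=C(\C)CC[C@H]12 | intermediate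
31 | (3S,3aR,6E,10E,12R,14E,15aR)-3-[(dimethylamino)methyl]-12-hydroxy-6,10,14-trimethyl-3a,4,5,8,9,12,13,15a-octahydrocyclotetradeca[b]furan-2(3H)-one | CN(C)C[C@H]1C(=O)O[C@H]2/C=C(\C)C[C@@H](O)/C=C(\C)CC/C=C(\C)CC[C@H]12 | intermediate
32 | (3S,3aR,6E,10E,12R,14E,15aR)-3-[(dimethylamino)methyl]-6,10,14-trimethyl-2-oxo-2,3,3a,4,5,8,9,12,13,15a-decahydrocyclotetradeca[b]furan-12-yl acetate | CN(C)C[C@H]1C(=O)O[C@H]2/C=C(\C)C[C@@H](OC(C)=O)/C=C(\C)CC/C=C(\C)CC[C@H]12 | intermediate
33 | 1-[(3S,3aR,6E,10E,12R,14E,15aR)-12-(acetyloxy)-6,10,14-trimethyl-2-oxo-2,3,3a,4,5,8,9,12,13,15a-decahydrocyclotetradeca[b]furan-3-yl]-N,N,N-trimethylmethanaminium iodide | C[N+](C)(C)C[C@H]1C(=O)O[C@H]2/C=C(\C)C[C@@H](OC(C)=O)/C=C(\C)CC/C=C(\C)CC[C@H]12.[I-] | intermediate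
34 | (3aR,6E,10E,12R,14E,15aS)-6,10,14-trimethyl-3-methylidene-2-oxo-2,3,3a,4,5,8,9,12,13,15a-decahydrocyclotetradeca[b]furan-12-yl acetate (cembrane locants: 1R,2S,6R; CNP0206931.1) | C=C1C(=O)O[C@H]2/C=C(\C)C[C@@H](OC(C)=O)/C=C(\C)CC/C=C(\C)CC[C@H]12 | target

## Step count and risks

Total step count: 17. Longest linear sequence: 16 steps (steps 1–5 and 7–17, from pent-3-yn-1-ol); step 6 is a one-step side branch.

Least certain steps:

**Step 13 (key step).** The conjugate addition may be outrun by allylic displacement of the lactone carboxylate at C4, or by γ-deprotonation at C2 followed by silylation to a 2-silyloxyfuran, which would erase the C2 configuration. The second stage may fail through slow C-alkylation of the silyl ketene acetal by the sparingly soluble iminium salt, so that simple protonation on work-up takes over. Fallback, from 24: a 1,4-addition of potassium vinyltrifluoroborate catalysed by monovalent rhodium ([RhCl(cod)]2, aqueous dioxane) is a neutral carbometalation that cannot displace the allylic oxygen. It should add anti to the C2 chain and give (4S,5R)-5-[(1E,4R,5E,9E)-4-{[tert-butyl(dimethyl)silyl]oxy}-10-iodo-2,6-dimethylundeca-1,5,9-trien-1-yl]-4-ethenyloxolan-2-one F1. Deprotonation of this lactone with LiN(iPr)2 at −78 °C and alkylation of the lithium enolate with 26 returns to 28.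

**Step 14.** Intermolecular coupling may outrun ring closure. Transmetalation may be slowed because the dimethylamino group coordinates boron. Zerovalent palladium may ionize the allylic C2–O bond, and aqueous base may open the lactone. Fallback, from 28: a Stille coupling with tributyl(vinyl)stannane (Pd2(dba)3, AsPh3) converts the iodide into the diene (3S,4R,5R)-5-[(1E,4R,5E,9E)-4-{[tert-butyl(dimethyl)silyl]oxy}-2,6,10-trimethyldodeca-1,5,9,11-tetraen-1-yl]-3-[(dimethylamino)methyl]-4-ethenyloxolan-2-one F2. Ring-closing metathesis of the two terminal alkenes (second-generation Grubbs catalyst, amine held as its camphorsulfonate salt, high dilution) gives the 13,14-didehydro derivative of 30 F3. Diimide (2-nitrobenzenesulfonylhydrazide, Et3N) then saturates the only disubstituted olefin and returns to 30.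

**Step 12.** Hydrogenolysis of the C–I bond or over-reduction of the enoate may accompany the semihydrogenation on palladium. Fallback, from 19, using neither hydrogen nor palladium: catalytic asymmetric addition of divinylzinc (chiral amino alcohol ligand, Re face) gives (3R,4E,7R,8E,12E)-7-{[tert-butyl(dimethyl)silyl]oxy}-13-iodo-5,9-dimethyltetradeca-1,4,8,12-tetraen-3-ol F4. Acylation with acryloyl chloride and Et3N gives (3R,4E,7R,8E,12E)-7-{[tert-butyl(dimethyl)silyl]oxy}-13-iodo-5,9-dimethyltetradeca-1,4,8,12-tetraen-3-yl prop-2-enoate F5. Ring-closing metathesis between the acrylate and the vinyl group (second-generation Grubbs catalyst) returns to 24.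

**Step 11.** Facial control may be insufficient for a β,β-disubstituted enal carrying a remote silyloxy group, or uncatalysed background addition may occur; either would give a mixture at the new carbinol. Fallback, from 19: uncontrolled addition of lithiated methyl propiolate (LiN(SiMe3)2, THF, −78 °C) gives 22 together with methyl (4R,5E,8R,9E,13E)-8-{[tert-butyl(dimethyl)silyl]oxy}-4-hydroxy-14-iodo-6,10-dimethylpentadeca-5,9,13-trien-2-ynoate F6. MnO2 oxidizes the mixture to methyl (5E,8R,9E,13E)-8-{[tert-butyl(dimethyl)silyl]oxy}-14-iodo-6,10-dimethyl-4-oxopentadeca-5,9,13-trien-2-ynoate F7. Reagent-controlled reduction of this alkynyl ketone with Alpine-borane (B-isopinocampheyl-9-BBN, the antipode giving 4S) returns to 22.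

## Further compounds

F1 | step 13 | (4S,5R)-5-[(1E,4R,5E,9E)-4-{[tert-butyl(dimethyl)silyl]oxy}-10-iodo-2,6-dimethylundeca-1,5,9-trien-1-yl]-4-ethenyloxolan-2-one | C1C(=O)O[C@@H](/C=C(\C)C[C@@H](O[Si](C)(C)C(C)(C)C)/C=C(\C)CC/C=C(\C)I)[C@@H]1C=C
F2 | step 14 | (3S,4R,5R)-5-[(1E,4R,5E,9E)-4-{[tert-butyl(dimethyl)silyl]oxy}-2,6,10-trimethyldodeca-1,5,9,11-tetraen-1-yl]-3-[(dimethylamino)methyl]-4-ethenyloxolan-2-one | CN(C)C[C@H]1C(=O)O[C@@H](/C=C(\C)C[C@@H](O[Si](C)(C)C(C)(C)C)/C=C(\C)CC/C=C(\C)C=C)[C@@H]1C=C
F3 | step 14 | 13,14-didehydro derivative of 30 (cembrane locants; C13=C14 geometry not defined) | CN(C)C[C@H]1C(=O)O[C@H]2/C=C(\C)C[C@@H](O[Si](C)(C)C(C)(C)C)/C=C(\C)CC/C=C(\C)C=C[C@H]12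
F4 | step 12 | (3R,4E,7R,8E,12E)-7-{[tert-butyl(dimethyl)silyl]oxy}-13-iodo-5,9-dimethyltetradeca-1,4,8,12-tetraen-3-ol | C=C[C@@H](O)/C=C(\C)C[C@@H](O[Si](C)(C)C(C)(C)C)/C=C(\C)CC/C=C(\C)I
F5 | step 12 | (3R,4E,7R,8E,12E)-7-{[tert-butyl(dimethyl)silyl]oxy}-13-iodo-5,9-dimethyltetradeca-1,4,8,12-tetraen-3-yl prop-2-enoate | C=CC(=O)O[C@H](C=C)/C=C(\C)C[C@@H](O[Si](C)(C)C(C)(C)C)/C=C(\C)CC/C=C(\C)I
F6 | step 11 | methyl (4R,5E,8R,9E,13E)-8-{[tert-butyl(dimethyl)silyl]oxy}-4-hydroxy-14-iodo-6,10-dimethylpentadeca-5,9,13-trien-2-ynoate | COC(=O)C#C[C@H](O)/C=C(\C)C[C@@H](O[Si](C)(C)C(C)(C)C)/C=C(\C)CC/C=C(\C)I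
F7 | step 11 | methyl (5E,8R,9E,13E)-8-{[tert-butyl(dimethyl)silyl]oxy}-14-iodo-6,10-dimethyl-4-oxopentadeca-5,9,13-trien-2-ynoate | COC(=O)C#CC(=O)/C=C(\C)C[C@@H](O[Si](C)(C)C(C)(C)C)/C=C(\C)CC/C=C(\C)I
A1 | alternative 1 | 14-membered lactone-fused trienol with free C6 hydroxyl, lacking the C17 methylene and the acetyl group (C1, C2, C6 arranged as in 34) | C1C(=O)O[C@H]2/C=C(\C)C[C@@H](O)/C=C(\C)CC/C=C(\C)CC[C@H]12
A2 | alternative 1 | trans-5-[(1E)-2-methyl-4-oxobut-1-en-1-yl]-4-[(3E)-3-methyloct-3-en-7-yn-1-yl]oxolan-2-one (ynal; C1, C2 arranged as in 34) | C1C(=O)O[C@@H](/C=C(\C)CC=O)[C@@H]1CC/C(C)=C/CCC#C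
A3 | alternative 2 | C6 tert-butyldimethylsilyl ether of the deacetyl target | C=C1C(=O)O[C@H]2/C=C(\C)C[C@@H](O[Si](C)(C)C(C)(C)C)/C=C(\C)CC/C=C(\C)CC[C@H]12
A4 | alternative 2 | tert-butyl(dimethyl){[(1R,2E,6E,10E,12E)-3,7,13-trimethylcyclotetradeca-2,6,10,12-tetraen-1-yl]oxy}silane (macrocyclic diene) | C1/C=C/C=C(\C)C[C@@H](O[Si](C)(C)C(C)(C)C)/C=C(\C)CC/C=C(\C)C1
A5 | alternative 2 | 2-bromoprop-2-enoic acid | C=C(Br)C(=O)O
A6 | alternative 3 | 14-membered lactone-fused carbocycle with phenylsulfonyl on C14 and silyl ether on C6, lacking C17 (one C14 epimer) | C1C(=O)O[C@H]2/C=C(\C)C[C@@H](O[Si](C)(C)C(C)(C)C)/C=C(\C)CC/C=C(\C)C[C@H](S(=O)(=O)c3ccccc3)[C@H]12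
A7 | alternative 3 | 16-membered macrolactone: C14 (phenylsulfonyl)acetate esterified to the C13 allylic alcohol (C14 configuration not defined) | C1C(=O)O[C@H]2/C=C(\C)C[C@@H](O[Si](C)(C)C(C)(C)C)/C=C(\C)CC/C=C(\C)COC(=O)C(S(=O)(=O)c3ccccc3)[C@H]12
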